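**Remark (assumption):** the SMILES is read as the trans-bromohydrin (3S,4S,6S)-4,8-dibromo-1,5,5,9-tetramethylspiro[5.5]undeca-1,8-dien-3-ol. Locants C1–C11 below are those of this spiro[5.5]undecane (ring A = C1–C6, ring B = C6–C11).

## Retrosynthetic overview

1. The target comes from an α′-bromo enone of ring A (hydride reduction, then inversion at C3); the C8 vinyl bromide of ring B comes from a C8 ketone through its tetrasubstituted enol triflate.
2. Ring A is cut in one operation at C2–C3 and C5–C6 into a carvone-derived dienone (ring B, C1, its methyl and C2) and the 1,3-dithiane of 3-methylbut-2-enal (C3, C4, C5 and the gem-dimethyl group).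
3. Enabling feature: the spiro carbon C6 is β to C8, so C5=C4–C3–C8(O⁻)–C7=C6 is a 3-oxido-1,5-diene. Its [3,3] shift makes the C5–C6 bond between two fully substituted carbons and leaves C3 as a ketene dithioacetal (acyl cation equivalent) 1,5 to the isopropenyl CH2 (C2), which closes ring A.
4. Stereochemical relay: C5 of (S)-carvone sets the C9 methyl (trans-dihydrocarvone), which sets the C8 carbinol (addition anti to methyl), which sets C6 ([3,3] shift); C8 and C9 then become sp2.
5. Ring order: ring B from the chiral pool, ring A in the key step.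

Key step: step 5

## Route

Step 1
Reactants: 1 (S)-(+)-carvone
Product: 2 (2S,5S)-2-methyl-5-(prop-1-en-2-yl)cyclohexan-1-one
Conditions: LiBH(s-Bu)3 (L-Selectride), THF, −78 °C; MeOH; NaOMe (cat.), MeOH, 23 °C; chromatography
Reagents that add atoms: none
Why: conjugate hydride reduction of the enone, followed by base equilibration, should place the new C2 methyl trans to the C5 isopropenyl group (both equatorial), and chromatography removes residual cis isomer.

Step 2
Reactants: 2 (2S,5S)-2-methyl-5-(prop-1-en-2-yl)cyclohexan-1-one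
Product: 4 (6S)-6-methyl-3-(prop-1-en-2-yl)cyclohex-2-en-1-one, via silyl enol ether 3 (not isolated)
Conditions: LiN(i-Pr)2, THF, −78 °C; Me3SiCl; solvent exchange; Pd(OAc)2 (1.05 equiv), MeCN, 23 °C
Reagents that add atoms: none
Why: kinetic deprotonation at the CH2 flank and Saegusa–Ito oxidation should give the dienone, removing the old carvone stereocentre and leaving only the methyl-bearing carbon that it controlled.

Step 3
Reactants: 5 3-methylbut-2-enal; 6 propane-1,3-dithiol
Product: 7 2-(2-methylprop-1-en-1-yl)-1,3-dithiane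
Conditions: BF3·OEt2 (cat.), CH2Cl2, −20 to 0 °C
Reagents that add atoms: none
Why: Lewis acid-catalysed dithioacetalisation of the aldehyde, with the β,β-dimethyl substitution disfavouring conjugate addition of the thiol.

Step 4
Reactants: 7 2-(2-methylprop-1-en-1-yl)-1,3-dithiane; 4 (6S)-6-methyl-3-(prop-1-en-2-yl)cyclohex-2-en-1-one
Product: 9 (1S,6S)-6-methyl-1-[2-(2-methylprop-1-en-1-yl)-1,3-dithian-2-yl]-3-(prop-1-en-2-yl)cyclohex-2-en-1-ol, via lithiated dithiane 8 (not isolated)
Conditions: n-BuLi, THF, −30 °C; then 4, −78 °C; AcOH quench at −78 °C; chromatography to a single diastereomer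
Reagents that add atoms: none
Why: kinetic α-1,2 addition of the allylic dithiane anion (Corey–Seebach acyl anion chemistry) should occur through the dithiane carbon, since the CMe2 terminus is blocked, and anti to the adjacent C6 methyl, which sets the carbinol centre.

Step 5
Reactants: 9 (1S,6S)-6-methyl-1-[2-(2-methylprop-1-en-1-yl)-1,3-dithian-2-yl]-3-(prop-1-en-2-yl)cyclohex-2-en-1-ol
Product: 12 (6R,9S)-1,5,5,9-tetramethyl-3,3-(propane-1,3-diyldisulfanediyl)spiro[5.5]undec-1-en-8-one, via potassium enolate 10 (not isolated), via keto ketene dithioacetal 11 (not isolated)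
Conditions: KH, 18-crown-6, THF, 0 to 23 °C; AcOH (1.1 equiv), −78 °C; solvent exchange to CH2Cl2; CF3CO2H (3 equiv), 0 °C
Reagents that add atoms: none
Why: The potassium alkoxide of 9 is a 3-oxido-1,5-diene (C5=C4–C3–C8(O⁻)–C7=C6) and should undergo a dithiane-accelerated anionic oxy-Cope [3,3] shift that breaks C3–C8 and forms C5–C6 between two fully substituted carbons, giving enolate 10. Acid then protonates the ketene dithioacetal of 11 at C4 to a 1,3-dithian-2-ylium ion, which the isopropenyl CH2 (C2) captures in a 6-endo-trig cation–olefin closure of ring A (C2–C3); proton loss from the tertiary C1 cation gives the trisubstituted C1=C2 alkene, the thermodynamic isomer under the acid. The closest known reaction types are the α-1,2 addition/anionic oxy-Cope sequence of 2-alkenyl-1,3-dithiane anions with cyclic enones and the ketene dithioacetal-initiated cationic olefin cyclisation. The only new stereocentre, C6, is set by the suprafacial shift across the C6=C7–C8 allyl unit of ring B, which delivers C5 to the face that carried the C3–C8 bond, anti to the C9 methyl; C3 and C5 bear identical substituent pairs, so no other stereochemical issue arises. The step needs the [3,3] shift to beat dissociation and re-addition at the isopropenyl terminus, which the six-membered transition state and the anion-stabilising dithiane should secure, and it needs attack on the cation by C2 in the Markovnikov sense, which the 1,1-disubstituted alkene and the six-membered ring should secure.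

Step 6
Reactants: 12 (6R,9S)-1,5,5,9-tetramethyl-3,3-(propane-1,3-diyldisulfanediyl)spiro[5.5]undec-1-en-8-one
Product: 14 (6R)-1,5,5,9-tetramethyl-3,3-(propane-1,3-diyldisulfanediyl)spiro[5.5]undeca-1,8-dien-8-yl trifluoromethanesulfonate, via silyl enol ether 13 (not isolated)
Conditions: Me3SiCl, NaI, Et3N, MeCN, 23 °C; pentane extraction; MeLi, THF, 0 °C; PhNTf2, −78 to 0 °C
Reagents that add atoms: N-phenylbis(trifluoromethanesulfonimide), O=S(=O)(N(c1ccccc1)S(=O)(=O)C(F)(F)F)C(F)(F)F
Why: thermodynamic silyl enol ether formation should favour the tetrasubstituted C8=C9 enol over the one toward the neopentyl C7, and cleavage with MeLi gives the regiodefined lithium enolate for O-triflation, which also removes the C9 stereocentre.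

Step 7
Reactants: 14 (6R)-1,5,5,9-tetramethyl-3,3-(propane-1,3-diyldisulfanediyl)spiro[5.5]undeca-1,8-dien-8-yl trifluoromethanesulfonate
Product: 15 (6R)-1,5,5,9-tetramethyl-3-oxospiro[5.5]undeca-1,8-dien-8-yl trifluoromethanesulfonate
Conditions: PhI(O2CCF3)2, MeCN/H2O (9:1), 0 °C
Reagents that add atoms: water, O
Why: oxidative hydrolysis of the 1,3-dithiane by the hypervalent iodine reagent should unmask the allylic dithioketal directly as the conjugated enone, while the enol triflate is inert.

Step 8
Reactants: 15 (6R)-1,5,5,9-tetramethyl-3-oxospiro[5.5]undeca-1,8-dien-8-yl trifluoromethanesulfonate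
Product: 16 (6R)-8-bromo-1,5,5,9-tetramethylspiro[5.5]undeca-1,8-dien-3-one
Conditions: Ni(OAc)2·4H2O (10 mol %), cycloocta-1,5-diene (25 mol %), Zn (20 mol %), LiBr (2 equiv), DMA/THF, 23 °C
Reagents that add atoms: lithium bromide, [Li+].[Br-]
Why: nickel-catalysed halogenation of an enol triflate (oxidative addition to zerovalent nickel, triflate/bromide exchange, C–Br reductive elimination) should give the vinyl bromide without moving the alkene.

Step 9
Reactants: 16 (6R)-8-bromo-1,5,5,9-tetramethylspiro[5.5]undeca-1,8-dien-3-one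
Product: 19 (4S,6S)-4,8-dibromo-1,5,5,9-tetramethylspiro[5.5]undeca-1,8-dien-3-one, via silyl dienol ether 17 (not isolated), via C4 epimer 18 (not isolated)
Conditions: LiN(SiMe3)2, THF, −78 °C; Me3SiCl; N-bromosuccinimide, −78 °C; then DBU (0.1 equiv), CH2Cl2, 0 °C
Reagents that add atoms: N-bromosuccinimide, O=C1CCC(=O)N1Br
Why: kinetic α′-deprotonation at C4, bromination of the cross-conjugated silyl dienol ether and base equilibration of the epimerisable α-bromo ketone should give the equatorial bromide, which lies cis to C7 because ring A should prefer the half-chair with C11 pseudoaxial (the other one presses the C1 methyl against the axial hydrogen at C10, whereas C8 is sp2 and has none).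

Step 10
Reactants: 19 (4S,6S)-4,8-dibromo-1,5,5,9-tetramethylspiro[5.5]undeca-1,8-dien-3-one
Product: 20 (3R,4S,6S)-4,8-dibromo-1,5,5,9-tetramethylspiro[5.5]undeca-1,8-dien-3-ol
Conditions: i-Bu2AlH, CH2Cl2, −78 °C
Reagents that add atoms: none
Why: 1,2-reduction in which the pseudoaxial C5 methyl (1,3 to the carbonyl) blocks axial attack, so the bulky hydride should enter equatorially and give the axial alcohol cis to the equatorial bromine.

Step 11
Reactants: 20 (3R,4S,6S)-4,8-dibromo-1,5,5,9-tetramethylspiro[5.5]undeca-1,8-dien-3-ol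
Product: 22 (3S,4S,6S)-4,8-dibromo-1,5,5,9-tetramethylspiro[5.5]undeca-1,8-dien-3-ol, via formate ester 21 (not isolated)
Conditions: HCO2H, PPh3, diisopropyl azodicarboxylate, THF, 0 to 23 °C; then NaHCO3, MeOH/H2O, 0 °C
Reagents that add atoms: formic acid, OC=O
Why: Mitsunobu reaction, in which formate displaces the activated axial C3 oxygen from the open equatorial side with inversion, and mild formate hydrolysis should then give the trans-diequatorial bromohydrin without epoxide formation.

## Compound list

1 | (S)-(+)-carvone, (5S)-2-methyl-5-(prop-1-en-2-yl)cyclohex-2-en-1-one | CC1=CC[C@@H](CC1=O)C(C)=C | starting material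
2 | (2S,5S)-2-methyl-5-(prop-1-en-2-yl)cyclohexan-1-one (trans-dihydrocarvone) | C[C@H]1CC[C@@H](CC1=O)C(C)=C | intermediate
3 | trimethyl{[(3S,6S)-6-methyl-3-(prop-1-en-2-yl)cyclohex-1-en-1-yl]oxy}silane | C[C@H]1CC[C@@H](C=C1O[Si](C)(C)C)C(C)=C | intermediate
4 | (6S)-6-methyl-3-(prop-1-en-2-yl)cyclohex-2-en-1-one | C[C@H]1CCC(=CC1=O)C(C)=C | intermediate
5 | 3-methylbut-2-enal | CC(C)=CC=O | starting material
6 | propane-1,3-dithiol | SCCCS | starting material
7 | 2-(2-methylprop-1-en-1-yl)-1,3-dithiane | CC(C)=CC1SCCCS1 | intermediate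
8 | 2-lithio-2-(2-methylprop-1-en-1-yl)-1,3-dithiane | [Li]C1(C=C(C)C)SCCCS1 | intermediate
9 | (1S,6S)-6-methyl-1-[2-(2-methylprop-1-en-1-yl)-1,3-dithian-2-yl]-3-(prop-1-en-2-yl)cyclohex-2-en-1-ol | C[C@H]1CCC(C(C)=C)=C[C@]1(O)C1(SCCCS1)C=C(C)C | intermediate
10 | potassium (3S,6S)-3-[1-(1,3-dithian-2-ylidene)-2-methylpropan-2-yl]-6-methyl-3-(prop-1-en-2-yl)cyclohex-1-en-1-olate | C[C@H]1CC[C@](C=C1[O-])(C(C)=C)C(C)(C)C=C1SCCCS1.[K+] | intermediate
11 | (2S,5S)-5-[1-(1,3-dithian-2-ylidene)-2-methylpropan-2-yl]-2-methyl-5-(prop-1-en-2-yl)cyclohexan-1-one | C[C@H]1CC[C@](CC1=O)(C(C)=C)C(C)(C)C=C1SCCCS1 | intermediate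
12 | (6R,9S)-1,5,5,9-tetramethyl-3,3-(propane-1,3-diyldisulfanediyl)spiro[5.5]undec-1-en-8-one (C3 ketone masked as its 1,3-dithiane) | C[C@H]1CC[C@]2(CC1=O)C(C)=CC1(SCCCS1)CC2(C)C | intermediate
13 | trimethyl{[(6R)-1,5,5,9-tetramethyl-3,3-(propane-1,3-diyldisulfanediyl)spiro[5.5]undeca-1,8-dien-8-yl]oxy}silane | CC1=C(O[Si](C)(C)C)C[C@@]2(CC1)C(C)=CC1(SCCCS1)CC2(C)C | intermediate
14 | (6R)-1,5,5,9-tetramethyl-3,3-(propane-1,3-diyldisulfanediyl)spiro[5.5]undeca-1,8-dien-8-yl trifluoromethanesulfonate | CC1=C(OS(=O)(=O)C(F)(F)F)C[C@@]2(CC1)C(C)=CC1(SCCCS1)CC2(C)C | intermediate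
15 | (6R)-1,5,5,9-tetramethyl-3-oxospiro[5.5]undeca-1,8-dien-8-yl trifluoromethanesulfonate | CC1=C(OS(=O)(=O)C(F)(F)F)C[C@@]2(CC1)C(C)=CC(=O)CC2(C)C | intermediate
16 | (6R)-8-bromo-1,5,5,9-tetramethylspiro[5.5]undeca-1,8-dien-3-one | CC1=C(Br)C[C@@]2(CC1)C(C)=CC(=O)CC2(C)C | intermediate
17 | {[(6S)-8-bromo-1,5,5,9-tetramethylspiro[5.5]undeca-1,3,8-trien-3-yl]oxy}trimethylsilane | CC1=C(Br)C[C@@]2(CC1)C(C)=CC(O[Si](C)(C)C)=CC2(C)C | intermediate
18 | (4R,6S)-4,8-dibromo-1,5,5,9-tetramethylspiro[5.5]undeca-1,8-dien-3-one | CC1=C(Br)C[C@@]2(CC1)C(C)=CC(=O)[C@H](Br)C2(C)C | intermediate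
19 | (4S,6S)-4,8-dibromo-1,5,5,9-tetramethylspiro[5.5]undeca-1,8-dien-3-one | CC1=C(Br)C[C@@]2(CC1)C(C)=CC(=O)[C@@H](Br)C2(C)C | intermediate
20 | (3R,4S,6S)-4,8-dibromo-1,5,5,9-tetramethylspiro[5.5]undeca-1,8-dien-3-ol | CC1=C(Br)C[C@@]2(CC1)C(C)=C[C@@H](O)[C@@H](Br)C2(C)C | intermediate
21 | (3S,4S,6S)-4,8-dibromo-1,5,5,9-tetramethylspiro[5.5]undeca-1,8-dien-3-yl formate | CC1=C(Br)C[C@@]2(CC1)C(C)=C[C@H](OC=O)[C@@H](Br)C2(C)C | intermediate
22 | (3S,4S,6S)-4,8-dibromo-1,5,5,9-tetramethylspiro[5.5]undeca-1,8-dien-3-ol | CC1=C[C@H](O)[C@@H](Br)C(C)(C)[C@]12CCC(C)=C(Br)C2 | target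

## Summary and risks

Total step count: 11. Longest linear sequence: 10 steps (steps 1, 2, 4, 5, 6, 7, 8, 9, 10, 11 from 1 to 22).

The three steps most likely to fail:

**Step 5 (key step).** The alkoxide may fragment into dienone and dithiane anion, which can re-add at the isopropenyl terminus; the congested [3,3] shift may be too slow; and the tertiary cation of the second stage may undergo a 1,2-shift before it loses a proton. The fallback sets out from 7 and 4 and comes back at 12. Compound 7 is lithiated (n-BuLi, THF, −30 °C) and silylated (Me3SiCl) to 2-(2-methylprop-1-en-1-yl)-2-(trimethylsilyl)-1,3-dithiane F1. This allylsilane is added to 4 in a Hosomi–Sakurai conjugate addition (TiCl4, CH2Cl2, −78 °C), which forms C5–C6 through the CMe2 terminus and gives 11 together with (2S,5R)-5-[1-(1,3-dithian-2-ylidene)-2-methylpropan-2-yl]-2-methyl-5-(prop-1-en-2-yl)cyclohexan-1-one F2. The two are diastereomers because the methyl-bearing centre is intact, so they are separated, and 11 is closed to 12 with CF3CO2H as in the second stage of step 5.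

**Step 9.** The equilibrium at C4 may not favour the needed epimer, and bromine may migrate to C2 or to the C1 methyl during enolisation. The fallback sets out from 16 and comes back at 22, so steps 10 and 11 are then not needed. Compound 16 is condensed with TsNHNH2 (EtOH, 60 °C) to N′-[(6R)-8-bromo-1,5,5,9-tetramethylspiro[5.5]undeca-1,8-dien-3-ylidene]-4-methylbenzenesulfonohydrazide F3. A Shapiro reaction with LiN(i-Pr)2 (THF, −78 to 0 °C) converts it into (6S)-8-bromo-1,5,5,9-tetramethylspiro[5.5]undeca-1,3,8-triene F4. N-Bromosuccinimide in acetone/H2O at 0 °C should then add bromine at C4 and water at the allylic C3 in anti fashion, giving the trans-bromohydrin 22. Here C4 is set by kinetic attack anti to the pseudoaxial C5 methyl, so this route gives the right isomer precisely when the conformational preference assumed in step 9 is reversed.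

**Step 11.** The activated axial allylic oxygen may ionise (allylic transposition, loss of configuration) or eliminate instead of being displaced. The fallback sets out from 19 and comes back at 22. A Meerwein–Ponndorf–Verley reduction (Al(Oi-Pr)3, i-PrOH, toluene, 80 °C), run under equilibrating conditions, should convert 19 into the thermodynamically preferred equatorial alcohol 22, since the axial epimer 20 suffers a 1,3-diaxial contact with the C5 methyl. This fallback makes no new compound (F0).

## Further compounds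

F1 | step 5 | 2-(2-methylprop-1-en-1-yl)-2-(trimethylsilyl)-1,3-dithiane | C[Si](C)(C)C1(C=C(C)C)SCCCS1
F2 | step 5 | (2S,5R)-5-[1-(1,3-dithian-2-ylidene)-2-methylpropan-2-yl]-2-methyl-5-(prop-1-en-2-yl)cyclohexan-1-one | C[C@H]1CC[C@@](CC1=O)(C(C)=C)C(C)(C)C=C1SCCCS1
F3 | step 9 | N′-[(6R)-8-bromo-1,5,5,9-tetramethylspiro[5.5]undeca-1,8-dien-3-ylidene]-4-methylbenzenesulfonohydrazide | CC1=C(Br)C[C@@]2(CC1)C(C)=CC(=NNS(=O)(=O)c1ccc(C)cc1)CC2(C)C
F4 | step 9 | (6S)-8-bromo-1,5,5,9-tetramethylspiro[5.5]undeca-1,3,8-triene | CC1=C(Br)C[C@@]2(CC1)C(C)=CC=CC2(C)C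
F0 | step 11 | none | none
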